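## Retrosynthetic overview

- Lignan numbering used here: C7 is the carbinol carbon, C8 the lactone β-carbon, C8' the lactone α-carbon, C7' the benzylic CH2.
- Last step is global O-debenzylation. Before it, the two halves are joined at the aryl–C7' bond by Rh-catalysed 1,4-addition of a dihydrobenzofuran-5-yl boronate to an α-methylene-γ-butyrolactone, with C8' equilibrated to trans.
- Key disconnection is C7–C8 with the polarity reversed on the lactone side. CrCl2 turns a 2-(methoxycarbonyl)allyl bromide into an ester homoenolate (d3) equivalent, whose β-carbon adds to O-benzylvanillin. One catalytic asymmetric step sets C7 and C8 at the final oxidation level.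
- The butyrolactone ring is closed only after that C–C bond, on the primary oxygen. The dihydrofuran ring is closed earlier, on the other fragment, by enantioselective Rh-carbenoid C–H insertion of an aryldiazoacetate made from 4-bromoguaiacol.
- Ring order: dihydrobenzofuran (step 4) and butyrolactone (step 9) are built independently; no ring is formed after the union.

Assumption: the antipode named for each chiral catalyst (the Rh2 carboxylate in step 4, the bis(oxazoline) ligand in step 9) is taken to give the configuration drawn; both mirror-image forms are accessible and the other one is used if the sense of induction proves opposite.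

## Route

Step 1
Reactants: 1 4-bromo-2-methoxyphenol
Product: 2 4-bromo-2-iodo-6-methoxyphenol
Conditions: NIS, TsOH·H2O (10 mol%), MeCN, 0 °C to rt
Reagents that add atoms: N-iodosuccinimide, O=C1CCC(=O)N1I
Why: Electrophilic aromatic iodination; the free hydroxyl directs to its only open ortho position because the para position carries bromine.

Step 2
Reactants: 2 4-bromo-2-iodo-6-methoxyphenol; 3 4-(benzyloxy)-3-methoxybenzyl alcohol
Product: 4 4-(benzyloxy)-3-methoxybenzyl 4-bromo-2-iodo-6-methoxyphenyl ether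
Conditions: PPh3, DIAD, THF, 0 °C to rt
Reagents that add atoms: none
Why: Mitsunobu etherification; the acidic ortho-iodophenol is O-alkylated by the activated primary benzylic alcohol.

Step 3
Reactants: 4 4-(benzyloxy)-3-methoxybenzyl 4-bromo-2-iodo-6-methoxyphenyl ether; 5 ethyl diazoacetate
Product: 6 ethyl 2-(2-{[4-(benzyloxy)-3-methoxyphenyl]methoxy}-5-bromo-3-methoxyphenyl)-2-diazoacetate
Conditions: Pd(PPh3)4 (5 mol%), Ag2CO3 (0.5 equiv), Et3N, PhMe, rt
Reagents that add atoms: none
Why: Pd-catalysed C–H arylation of a diazoacetate; zerovalent palladium inserts into C–I (not C–Br) at rt and the silver salt assists deprotonative coupling with the diazo group retained.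

Step 4
Reactants: 6 ethyl 2-(2-{[4-(benzyloxy)-3-methoxyphenyl]methoxy}-5-bromo-3-methoxyphenyl)-2-diazoacetate
Product: 8 ethyl (2S,3S)-2-[4-(benzyloxy)-3-methoxyphenyl]-5-bromo-7-methoxy-2,3-dihydro-1-benzofuran-3-carboxylate (trans ester), via cis ester 7 (not isolated)
Conditions: Rh2(R-PTTL)4 [dirhodium tetrakis(N-phthaloyl-(R)-tert-leucinate)] (1 mol%), PhMe, −60 °C; then NaOEt (0.5 equiv), EtOH, 0 °C to rt
Reagents that add atoms: none
Why: Enantioselective intramolecular 1,5 C–H insertion of a donor/acceptor rhodium carbenoid into the benzylic ether C–H sets C2 (S) and gives the kinetic cis ester; ethoxide then epimerises only C3 to the thermodynamic trans ester.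

Step 5
Reactants: 8 ethyl (2S,3S)-2-[4-(benzyloxy)-3-methoxyphenyl]-5-bromo-7-methoxy-2,3-dihydro-1-benzofuran-3-carboxylate
Product: 9 [(2S,3R)-2-[4-(benzyloxy)-3-methoxyphenyl]-5-bromo-7-methoxy-2,3-dihydro-1-benzofuran-3-yl]methanol
Conditions: LiBH4, THF, 0 °C to rt; aq. NH4Cl
Reagents that add atoms: none
Why: Chemoselective ester reduction by borohydride; aryl bromide, benzyl ether and both stereocentres are untouched (the C3 descriptor changes by CIP priority only).

Step 6
Reactants: 9 [(2S,3R)-2-[4-(benzyloxy)-3-methoxyphenyl]-5-bromo-7-methoxy-2,3-dihydro-1-benzofuran-3-yl]methanol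
Product: 10 [(2S,3R)-2-[4-(benzyloxy)-3-methoxyphenyl]-7-methoxy-5-(4,4,5,5-tetramethyl-1,3,2-dioxaborolan-2-yl)-2,3-dihydro-1-benzofuran-3-yl]methanol
Conditions: B2pin2, PdCl2(dppf) (3 mol%), KOAc, 1,4-dioxane, 85 °C
Reagents that add atoms: bis(pinacolato)diboron, CC1(C)OB(OC1(C)C)B1OC(C)(C)C(C)(C)O1
Why: Miyaura borylation of the aryl bromide; the acetate base tolerates the free primary alcohol and the benzylic ethers.

Step 7
Reactants: 11 methyl acrylate; 12 (tert-butyldimethylsilyloxy)acetaldehyde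
Product: 13 methyl 4-[(tert-butyldimethylsilyl)oxy]-3-hydroxy-2-methylidenebutanoate (racemic)
Conditions: DABCO (0.5 equiv), neat acrylate (3 equiv), rt, 3 d
Reagents that add atoms: none
Why: Morita–Baylis–Hillman reaction with a reactive α-oxygenated aldehyde; the carbinol stereocentre is irrelevant because step 8 destroys it.

Step 8
Reactants: 13 methyl 4-[(tert-butyldimethylsilyl)oxy]-3-hydroxy-2-methylidenebutanoate
Product: 14 methyl (2Z)-2-(bromomethyl)-4-[(tert-butyldimethylsilyl)oxy]but-2-enoate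
Conditions: NBS, Me2S, CH2Cl2, −20 °C to rt
Reagents that add atoms: N-bromosuccinimide, O=C1CCC(=O)N1Br
Why: Corey–Kim-type activation of the allylic alcohol followed by SN2' attack of bromide gives the rearranged, thermodynamically preferred Z bromide without acid that would cleave the silyl ether.

Step 9
Reactants: 14 methyl (2Z)-2-(bromomethyl)-4-[(tert-butyldimethylsilyl)oxy]but-2-enoate (1.5 equiv); 15 4-(benzyloxy)-3-methoxybenzaldehyde
Product: 18 (4R)-4-[(R)-[4-(benzyloxy)-3-methoxyphenyl](hydroxy)methyl]-3-methylideneoxolan-2-one, via bis-silyl ether 16 (not isolated), via diol ester 17 (not isolated)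
Conditions: CrCl2 (10 mol%), (R,R)-3,6-diphenyl-1,8-bis(4-isopropyl-4,5-dihydro-1,3-oxazol-2-yl)-9H-carbazole (12 mol%), Mn powder, TMSCl, iPr2NEt, THF, rt; then TBAF, THF, 0 °C; AcOH quench
Reagents that add atoms: chlorotrimethylsilane, C[Si](C)(C)Cl (its silyl group is carried only by 16)
Why: Proposed new method: CrCl2 (divalent chromium, regenerated by Mn and TMSCl) reduces bromide 14 to a 2-(methoxycarbonyl)allyl species of trivalent chromium, an ester homoenolate (d3) equivalent, so the enoate β-carbon (an electrophile in normal polarity) attacks the electrophilic aldehyde carbon of 15 through a closed Zimmerman–Traxler chair in which the Z-disposed CH2OTBS group enforces the 7,8-syn relationship and the tridentate ligand selects the Re face (7R,8R), after which fluoride frees both oxygens and the primary alkoxide closes the less substituted lactone, with alkoxide exchange funnelling any 5-aryl isomer to it; the closest known reaction type is the catalytic asymmetric Nozaki–Hiyama–Kishi 2-(alkoxycarbonyl)allylation that gives cis-β,γ-disubstituted α-methylene-γ-butyrolactones from Z bromides.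

Step 10
Reactants: 18 (4R)-4-[(R)-[4-(benzyloxy)-3-methoxyphenyl](hydroxy)methyl]-3-methylideneoxolan-2-one (1.3 equiv); 10 [(2S,3R)-2-[4-(benzyloxy)-3-methoxyphenyl]-7-methoxy-5-(4,4,5,5-tetramethyl-1,3,2-dioxaborolan-2-yl)-2,3-dihydro-1-benzofuran-3-yl]methanol
Product: 20 (3R,4R)-3-{[(2S,3R)-2-[4-(benzyloxy)-3-methoxyphenyl]-3-(hydroxymethyl)-7-methoxy-2,3-dihydro-1-benzofuran-5-yl]methyl}-4-[(R)-[4-(benzyloxy)-3-methoxyphenyl](hydroxy)methyl]oxolan-2-one, via cis lactone 19 (not isolated)
Conditions: [Rh(OH)(cod)]2 (2.5 mol%), K3PO4, 1,4-dioxane/H2O 20:1, 50 °C; then DBU, 50 °C; aq. citric acid work-up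
Reagents that add atoms: none
Why: Hayashi–Miyaura-type Rh-catalysed conjugate addition puts the aryl group on the exocyclic CH2, the rhodium enolate is protonated mainly anti to the C4 substituent (cis lactone 19), and DBU equilibrates the acidic C3 centre to the more stable trans (3R) lactone without touching C4 or C7.

Step 11
Reactants: 20 (3R,4R)-3-{[(2S,3R)-2-[4-(benzyloxy)-3-methoxyphenyl]-3-(hydroxymethyl)-7-methoxy-2,3-dihydro-1-benzofuran-5-yl]methyl}-4-[(R)-[4-(benzyloxy)-3-methoxyphenyl](hydroxy)methyl]oxolan-2-one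
Product: 21 (3R,4R)-4-[(R)-hydroxy(4-hydroxy-3-methoxyphenyl)methyl]-3-{[(2S,3R)-2-(4-hydroxy-3-methoxyphenyl)-3-(hydroxymethyl)-7-methoxy-2,3-dihydro-1-benzofuran-5-yl]methyl}oxolan-2-one (target)
Conditions: H2 (1 atm), 10% Pd/C, NaHCO3 (solid), EtOAc/EtOH, rt, stopped after 2 equiv H2
Reagents that add atoms: none
Why: Catalytic hydrogenolysis of the two aryl benzyl ethers under neutral, buffered, ambient conditions, where the benzylic C7–OH and the dihydrofuran C2–O bonds (which need acid or forcing conditions to cleave) are retained.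

## Compound list

1 | 4-bromo-2-methoxyphenol | COc1cc(Br)ccc1O | starting material
2 | 4-bromo-2-iodo-6-methoxyphenol | COc1cc(Br)cc(I)c1O | intermediate
3 | 4-(benzyloxy)-3-methoxybenzyl alcohol | COc1cc(CO)ccc1OCc1ccccc1 | starting material
4 | 4-(benzyloxy)-3-methoxybenzyl 4-bromo-2-iodo-6-methoxyphenyl ether | COc1cc(Br)cc(I)c1OCc1ccc(OCc2ccccc2)c(OC)c1 | intermediate
5 | ethyl diazoacetate | CCOC(=O)C=[N+]=[N-] | starting material
6 | ethyl 2-(2-{[4-(benzyloxy)-3-methoxyphenyl]methoxy}-5-bromo-3-methoxyphenyl)-2-diazoacetate | CCOC(=O)C(=[N+]=[N-])c1cc(Br)cc(OC)c1OCc1ccc(OCc2ccccc2)c(OC)c1 | intermediate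
7 | ethyl (2S,3R)-2-[4-(benzyloxy)-3-methoxyphenyl]-5-bromo-7-methoxy-2,3-dihydro-1-benzofuran-3-carboxylate (cis) | COc1cc([C@H]2Oc3c(OC)cc(Br)cc3[C@H]2C(=O)OCC)ccc1OCc1ccccc1 | intermediate
8 | ethyl (2S,3S)-2-[4-(benzyloxy)-3-methoxyphenyl]-5-bromo-7-methoxy-2,3-dihydro-1-benzofuran-3-carboxylate (trans) | COc1cc([C@H]2Oc3c(OC)cc(Br)cc3[C@@H]2C(=O)OCC)ccc1OCc1ccccc1 | intermediate
9 | [(2S,3R)-2-[4-(benzyloxy)-3-methoxyphenyl]-5-bromo-7-methoxy-2,3-dihydro-1-benzofuran-3-yl]methanol | COc1cc([C@H]2Oc3c(OC)cc(Br)cc3[C@@H]2CO)ccc1OCc1ccccc1 | intermediate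
10 | [(2S,3R)-2-[4-(benzyloxy)-3-methoxyphenyl]-7-methoxy-5-(4,4,5,5-tetramethyl-1,3,2-dioxaborolan-2-yl)-2,3-dihydro-1-benzofuran-3-yl]methanol | COc1cc([C@H]2Oc3c(OC)cc(B4OC(C)(C)C(C)(C)O4)cc3[C@@H]2CO)ccc1OCc1ccccc1 | intermediate
11 | methyl acrylate | C=CC(=O)OC | starting material
12 | (tert-butyldimethylsilyloxy)acetaldehyde | CC(C)(C)[Si](C)(C)OCC=O | starting material
13 | methyl 4-[(tert-butyldimethylsilyl)oxy]-3-hydroxy-2-methylidenebutanoate (racemic) | C=C(C(=O)OC)C(O)CO[Si](C)(C)C(C)(C)C | intermediate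
14 | methyl (2Z)-2-(bromomethyl)-4-[(tert-butyldimethylsilyl)oxy]but-2-enoate | BrC/C(C(=O)OC)=C\CO[Si](C)(C)C(C)(C)C | intermediate
15 | 4-(benzyloxy)-3-methoxybenzaldehyde | COc1cc(C=O)ccc1OCc1ccccc1 | starting material
16 | methyl (3R,4R)-4-[4-(benzyloxy)-3-methoxyphenyl]-3-{[(tert-butyldimethylsilyl)oxy]methyl}-2-methylidene-4-[(trimethylsilyl)oxy]butanoate | C=C(C(=O)OC)[C@H](CO[Si](C)(C)C(C)(C)C)[C@@H](O[Si](C)(C)C)c1ccc(OCc2ccccc2)c(OC)c1 | intermediate
17 | methyl (3R,4R)-4-[4-(benzyloxy)-3-methoxyphenyl]-4-hydroxy-3-(hydroxymethyl)-2-methylidenebutanoate | C=C(C(=O)OC)[C@H](CO)[C@@H](O)c1ccc(OCc2ccccc2)c(OC)c1 | intermediate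
18 | (4R)-4-[(R)-[4-(benzyloxy)-3-methoxyphenyl](hydroxy)methyl]-3-methylideneoxolan-2-one | C=C1C(=O)OC[C@@H]1[C@@H](O)c1ccc(OCc2ccccc2)c(OC)c1 | intermediate
19 | (3S,4R)-3-{[(2S,3R)-2-[4-(benzyloxy)-3-methoxyphenyl]-3-(hydroxymethyl)-7-methoxy-2,3-dihydro-1-benzofuran-5-yl]methyl}-4-[(R)-[4-(benzyloxy)-3-methoxyphenyl](hydroxy)methyl]oxolan-2-one (cis) | COc1cc([C@H]2Oc3c(OC)cc(C[C@@H]4C(=O)OC[C@@H]4[C@@H](O)c4ccc(OCc5ccccc5)c(OC)c4)cc3[C@@H]2CO)ccc1OCc1ccccc1 | intermediate
20 | (3R,4R)-3-{[(2S,3R)-2-[4-(benzyloxy)-3-methoxyphenyl]-3-(hydroxymethyl)-7-methoxy-2,3-dihydro-1-benzofuran-5-yl]methyl}-4-[(R)-[4-(benzyloxy)-3-methoxyphenyl](hydroxy)methyl]oxolan-2-one (trans) | COc1cc([C@H]2Oc3c(OC)cc(C[C@H]4C(=O)OC[C@@H]4[C@@H](O)c4ccc(OCc5ccccc5)c(OC)c4)cc3[C@@H]2CO)ccc1OCc1ccccc1 | intermediate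
21 | (3R,4R)-4-[(R)-hydroxy(4-hydroxy-3-methoxyphenyl)methyl]-3-{[(2S,3R)-2-(4-hydroxy-3-methoxyphenyl)-3-(hydroxymethyl)-7-methoxy-2,3-dihydro-1-benzofuran-5-yl]methyl}oxolan-2-one | COc1cc([C@H]2Oc3c(OC)cc(C[C@H]4C(=O)OC[C@@H]4[C@@H](O)c4ccc(O)c(OC)c4)cc3[C@@H]2CO)ccc1O | target

## Step count and risks

Total step count: 11. Longest linear sequence: 8 (steps 1 to 6, then 10 and 11); the lactone branch is steps 7 to 9.

**Step 9 (key step).** Risks are β-elimination of silyloxide from the allylmetal, modest enantioselectivity with the electron-rich aldehyde, and closure to the 5-aryl lactone instead of 18. The fallback changes the d3 reagent from a catalytic organochromium to a preformed allylboronate. It sets out from 14 and 15 and returns at 17. Bromide 14 is borylated (B2pin2, CuCl, KOAc, DMF) to methyl (2E)-4-[(tert-butyldimethylsilyl)oxy]-2-[(4,4,5,5-tetramethyl-1,3,2-dioxaborolan-2-yl)methyl]but-2-enoate F1, which has the same alkene geometry as 14 (the descriptor changes only because boron ranks below oxygen) and cannot β-eliminate. F1 adds to 15 under chiral phosphoric acid catalysis (TRIP, whose handedness is selected for the configuration drawn; PhMe) through the same chair transition state to give the syn adduct methyl (3R,4R)-4-[4-(benzyloxy)-3-methoxyphenyl]-3-{[(tert-butyldimethylsilyl)oxy]methyl}-4-hydroxy-2-methylidenebutanoate F2. TBAF then gives 17, which closes to 18 as in step 9.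

**Step 10.** Risks are oxidation of the free benzylic alcohol by a rhodium alkoxide/hydride shuttle, incomplete cis-to-trans equilibration, and lactone opening under base. The fallback replaces conjugate addition and protonation by a Heck reaction and a directed hydrogenation. It sets out from 9 and 18 and returns at 20, and it also bypasses step 6. Heck coupling (Pd(OAc)2, P(o-tol)3, Et3N, DMF, 90 °C) gives (3E,4R)-3-{[(2S,3R)-2-[4-(benzyloxy)-3-methoxyphenyl]-3-(hydroxymethyl)-7-methoxy-2,3-dihydro-1-benzofuran-5-yl]methylidene}-4-[(R)-[4-(benzyloxy)-3-methoxyphenyl](hydroxy)methyl]oxolan-2-one F3. Hydroxyl-directed hydrogenation with [Rh(nbd)(dppb)]BF4 and H2 in CH2Cl2 then delivers hydrogen to C3 from the face of the carbinol substituent, giving trans lactone 20 directly.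

**Step 4.** Risks are enantiomeric excess below what a single-enantiomer target needs (any shortfall ends up as a remote diastereomer of 21 that is hard to remove) and an opposite sense of induction.

Further compounds

F1 | step 9 | methyl (2E)-4-[(tert-butyldimethylsilyl)oxy]-2-[(4,4,5,5-tetramethyl-1,3,2-dioxaborolan-2-yl)methyl]but-2-enoate | COC(=O)C(/CB1OC(C)(C)C(C)(C)O1)=C/CO[Si](C)(C)C(C)(C)C
F2 | step 9 | methyl (3R,4R)-4-[4-(benzyloxy)-3-methoxyphenyl]-3-{[(tert-butyldimethylsilyl)oxy]methyl}-4-hydroxy-2-methylidenebutanoate | C=C(C(=O)OC)[C@H](CO[Si](C)(C)C(C)(C)C)[C@@H](O)c1ccc(OCc2ccccc2)c(OC)c1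
F3 | step 10 | (3E,4R)-3-{[(2S,3R)-2-[4-(benzyloxy)-3-methoxyphenyl]-3-(hydroxymethyl)-7-methoxy-2,3-dihydro-1-benzofuran-5-yl]methylidene}-4-[(R)-[4-(benzyloxy)-3-methoxyphenyl](hydroxy)methyl]oxolan-2-one | COc1cc([C@H]2Oc3c(OC)cc(/C=C4/C(=O)OC[C@@H]4[C@@H](O)c4ccc(OCc5ccccc5)c(OC)c4)cc3[C@@H]2CO)ccc1OCc1ccccc1
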